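Remarks on conventions and one assumption
- Carbons keep the germacrane numbers C1–C15 at every stage: C14 is the ester carbon on C10, C15 the methyl on C4, C11–C13 the three-carbon unit on C7. Ring A is C10, C1–C5; ring B is C5–C10. α is the face of ring B that carries the C6 oxygen, β the other face.
- Assumption: adduct 5 is written with the absolute configuration the route needs. The sense of induction of the gadolinium–pybox catalyst is to be established on the first run.

## Analysis of the target

Target 32 is a germacranolide: a ten-membered carbocycle C1–C10 with a trans-fused α-methylene-γ-lactone across C6/C7 (O on C6, C11 on C7). C10 carries a methyl ester, C9 an acetate and C8 a (2S,3R)-2,3-dimethyloxirane-2-carboxylate. The ring holds a dienoate, C10=C1 (ring-cis, ester outside) conjugated with Z C2=C3, and a trans epoxide C4–C5 with the C15 methyl on C4. The ring stereocentres are 4R,5R,6S,7R,8S,9S: O6 and C11 are trans, C11 and O8 cis, O8 and O9 trans, and the epoxide oxygen sits on the outer face of what was an E C4=C5 bond. Two further centres lie in the epoxy ester. The sensitive groups are the Michael-acceptor methylene lactone, two epoxides, base-labile esters on a vicinal diol and a medium-ring polyene open to isomerisation and transannular reaction. The difficulty is a ten-membered ring with three defined alkene geometries next to four contiguous oxygenated or branched centres. The plan rests on one feature: C10=C1–C2=C3 together with the oxidised C4–C5 bond is a cyclodeca-1,3,5-triene, the open valence isomer of a bicyclo[4.4.0]deca-2,4-diene whose shared bond is C5–C10.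

## Retrosynthetic reasoning

**32 to 31.** The C4–O and C5–O bonds are cut first. Triene 31 has only one electron-rich, strained alkene, the E trisubstituted C4=C5 bond, so an electrophilic oxygen donor should find it. The forward step must work cold, because 31 can reclose thermally.

**31 to 30.** The C5–C10 bond is re-formed on paper, which turns the medium-ring problem into a decalin problem. Diene 30 already carries every carbon and oxygen of the target, and the alkene geometries of 31 then follow from orbital symmetry instead of a macrocyclisation. The forward step is a photochemical conrotatory opening. A pseudo-equatorial substituent on C5 or C10 swings outward and a pseudo-axial one inward, so C6 must be pseudo-equatorial and C9 pseudo-axial on ring A. The trans lactone locks ring B in one chair, and only the cis-fused isomer with ring A on the α face (H5 and the ester β) meets this demand in that chair. The other cis-fused isomer has the reverse twist and would be expected to give the 4Z, ring-trans triene. For this reason 30 is drawn with H5 and CO2Me β.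

**30 to 28.** The homoannular diene is taken back through allylic alcohol 29 to enone 28. An enone is inert to the oxidants and acylating agents used on ring B, so the fragile diene appears only one step before irradiation.

**28 to 24.** The lactone C12–O6 bond is cut and C12 is lowered to an allylic alcohol (diol 25, bis-silyl ether 24). The exocyclic methylene is then carried from the start and never has to be installed on a lactone enolate in the presence of esters.

**24 to 17 and 21.** The two ester C–O bonds are cut. Acid 21 comes from tiglic acid 18 by reduction (19), asymmetric epoxidation (20) and oxidation, so the side-chain centres are set independently of the ring.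

**17 to 13.** The 8β,9α diol is trans-diaxial, the less stable arrangement, so each hydroxyl is traced back to a ketone (17 from 16 and 15, 14 from 13). A hydride that enters equatorially leaves an axial alcohol. The axial C5–C4 bond closes the α face at C9, and the 9α hydroxyl then directs hydride to the α face of C8.

**13 to 7 and 9.** The C7–C11 bond is cut next to the C9 carbonyl (conjugate addition of the alkenyl unit from bromide 9, prepared from 8). The C8 oxygen is introduced on the resulting enolate. The C6 silyl ether and the convex face together place C11 trans to O6.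

**7 to 2 and 4.** The C6 carbinol of 6 comes from a quinone carbonyl of adduct 5. Cutting C10–C1 and C4–C5 of 5 gives quinone ester 2 (from hydroquinone 1) and siloxydiene 4 (from ethyl vinyl ketone 3). The Diels–Alder reaction must give the cis fusion and the absolute configuration. Every later centre except C8 is then set from the convex face, which is exactly what puts ring A cis to O6 as 30 requires.

## Alternatives that were turned down

Alternative 1: The ring would be built by enone–alkene photocycloaddition of enone lactone A2 with 1-methylcyclobutene A3. This forms C10–C1 and C4–C5 and gives the bicyclo[2.2.0]hexane adduct A1; thermal cycloreversion then cleaves C5–C10 and C1–C4. In its favour, the absolute configuration comes from the chiral pool, the thermal opening is irreversible and there is no torquoselectivity to control; on these points it is stronger than the chosen route. Against it, A1 carries C14 as a methyl group and C2–C3 as a saturated bridge. The ester and the third double bond would have to be introduced on a ten-membered diene that undergoes Cope rearrangement at the temperatures of the cycloreversion. The head-to-head/head-to-tail and facial outcome of the cycloaddition are uncertain, and the ring-cis C10=C1 geometry is not guaranteed. At least six steps would follow the key step, against one here.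

Alternative 2: Alkoxide A5 (ethynyl on C10, isopropenyl on C5) would undergo an anionic oxy-Cope shift that makes C2–C3 and breaks C5–C10, giving ten-membered enone A4 with E C4=C5. In its favour, the step is well precedented, irreversible and needs no light; it is the more predictable ring expansion. Against it, A4 has a ketone at C10 and a CH2 at C3. The ester carbon must be added later through a dienyl triflate whose regiochemistry and C10=C1 geometry are uncontrolled, and the C9 centre next to the ketone can epimerise. Four protecting groups have to be removed and three oxidations and two acylations carried out on the flexible ring, roughly eight to ten steps after the key step. The chosen route does all of this on a rigid decalin before the ring is opened.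

Alternative 3: Seco aldehyde A7 with a C10 vinyl iodide would be closed at C9–C10 by CrCl2 with catalytic NiCl2 to give carbinol A6. In its favour, it is convergent, tolerant of the lactone, and fixes the dienoate geometry in the acyclic iodide; it does not depend on photochemistry. Against it, a ten-membered ring with three sp2 pairs must be closed against transannular strain and in competition with dimerisation. The C9 configuration is set under weak control next to an epimerisable α-alkoxy aldehyde, the Z,Z,E trienyl iodide is itself hard to make, and C14 must still be oxidised to the ester. In the chosen route the ring is made by breaking a bond of a preformed bicycle, so there is no entropic penalty or high dilution, and C9 is set on a chair.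

Key step: step 21

## Route

Step 1
Reactants: 1 methyl 2,5-dihydroxybenzoate
Product: 2 methyl 3,6-dioxocyclohexa-1,4-diene-1-carboxylate
Conditions: Ag2O, MgSO4, Et2O, 25 °C; filtered and used at once
Reagents that add atoms: none
Why: Two-electron oxidation of the hydroquinone by Ag2O gives the quinone ester; the drying agent takes up the water so that the labile quinone can be used directly.

Step 2
Reactants: 3 pent-1-en-3-one (ethyl vinyl ketone)
Product: 4 (Z)-3-(tert-butyldimethylsilyloxy)penta-1,3-diene
Conditions: TBSOTf, Et3N, Et2O, 0 °C
Reagents that add atoms: tert-butyldimethylsilyl triflate, CC(C)(C)[Si](C)(C)OS(=O)(=O)C(F)(F)F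
Why: Soft enolisation of the ketone on its CH2 side gives the cross-conjugated silyl dienol ether with the usual Z geometry (methyl cis to oxygen), which puts the methyl on the outside of the s-cis diene.

Step 3
Reactants: 2 quinone ester; 4 siloxydiene
Product: 5 cis-fused enedione adduct
Conditions: Gd(OTf)3 (10 mol %), iPr-pybox (12 mol %) as the single enantiomer that gives 5, 4 Å MS, CH2Cl2, −78 °C
Reagents that add atoms: none
Why: Diels–Alder reaction at the ester-bearing double bond of the quinone, activated by two-point binding of the C9 carbonyl and the ester to the chiral Lewis acid; the nucleophilic terminus C4 of the diene joins C5, so C10–C1 and C4–C5 form suprafacially and the fusion is cis. The endo mode puts C15 cis to C6 (a centre erased later), and the catalyst fixes the absolute configuration of C5 and C10.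

Step 4
Reactants: 5 enedione adduct
Product: 6 6α-hydroxy enone
Conditions: NaBH4, CeCl3·7H2O, MeOH–CH2Cl2, −78 °C
Reagents that add atoms: none
Why: Luche 1,2-reduction; hydride reaches the folded cis-fused enedione from its convex β face and attacks C6, whose neighbour C5 shows only hydrogen on that face, in preference to C9, which is flanked by the quaternary C10 with its ester on the convex face. The alcohol is therefore 6α, cis to the C5–C4 bond.

Step 5
Reactants: 6 hydroxy enone
Product: 7 6α-silyl ether
Conditions: TBSOTf, 2,6-lutidine, CH2Cl2, −78 °C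
Reagents that add atoms: tert-butyldimethylsilyl triflate, CC(C)(C)[Si](C)(C)OS(=O)(=O)C(F)(F)F
Why: Silylation of the secondary allylic alcohol at low temperature with a hindered base leaves the enone and the ring A enol ether untouched.

Step 6
Reactants: 8 2-bromoprop-2-en-1-ol
Product: 9 (2-bromoprop-2-enyloxy)(tert-butyl)dimethylsilane
Conditions: TBSCl, imidazole, CH2Cl2, 25 °C
Reagents that add atoms: tert-butyldimethylsilyl chloride, CC(C)(C)[Si](C)(C)Cl
Why: Standard silyl protection of the primary allylic alcohol.

Step 7
Reactants: 7 enone silyl ether; 9 vinyl bromide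
Product: 13 7β-alkenyl-8α-hydroxy-9-ketone, via alkenyllithium 10 (not isolated), via lithium dialkenylcuprate 11 (not isolated), via lithium enolate 12 (not isolated)
Conditions: 9, t-BuLi (2 equiv), Et2O, −78 °C; CuBr·SMe2 (0.5 equiv); 7, −78 to −40 °C; then 2-(phenylsulfonyl)-3-phenyloxaziridine, −78 °C; NH4Cl
Reagents that add atoms: 2-(phenylsulfonyl)-3-phenyloxaziridine, O=S(=O)(c1ccccc1)N1OC1c1ccccc1
Why: Bromine–lithium exchange and transmetalation give the Gilman reagent, which adds 1,4 to the C9 enone at C7 anti to the C6 silyl ether and from the convex face, so C11 is 7β and trans to O6. The enolate is then hydroxylated at C8 in the same flask (Davis oxidation); the C8 configuration (expected α, anti to the new side chain) does not matter because C8 is oxidised in step 9.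

Step 8
Reactants: 13 hydroxy ketone
Product: 14 8α,9α-diol
Conditions: LiBH(s-Bu)3, THF, −78 to −40 °C; then NaOH, H2O2
Reagents that add atoms: none
Why: The bulky borohydride attacks the C9 ketone along the equatorial trajectory from the β side, because the axial approach on the α face is closed by the axial C5–C4 bond (1,3 to C9); the 9α alcohol is axial. No enone is present at this stage and the hindered ester is inert at low temperature.

Step 9
Reactants: 14 diol
Product: 15 9α-hydroxy-8-ketone
Conditions: IBX, DMSO, 25 °C
Reagents that add atoms: none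
Why: IBX oxidises the equatorial, less hindered C8 hydroxyl and leaves the axial, neopentyl C9 hydroxyl; it does not cleave 1,2-diols. If it also dehydrogenates the ring A enol ether, the product is simply 16.

Step 10
Reactants: 15 ketol silyl enol ether
Product: 16 ring A enone
Conditions: Pd(OAc)2 (1.1 equiv), MeCN, 25 °C
Reagents that add atoms: none
Why: Ito–Saegusa oxidation: the silyl enol ether gives a palladium enolate at C2, and β-hydride elimination from C1 gives the C1=C2 enone with the C3 carbonyl regiospecifically. The enone keeps ring A inert until the end of the route.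

Step 11
Reactants: 16 ketol enone
Product: 17 8β,9α-diol
Conditions: Me4NBH(OAc)3, MeCN–AcOH, −30 °C
Reagents that add atoms: none
Why: Evans–Saksena reduction: the triacetoxyborohydride binds the 9α hydroxyl and delivers hydride to the α face of the C8 ketone, and the β face is screened as well by the axial ester on C10. The diol is trans-diaxial; the ring A enone has no directing group and is not reduced.

Step 12
Reactants: 18 tiglic acid
Product: 19 (E)-2-methylbut-2-en-1-ol
Conditions: LiAlH4, Et2O, 0 °C
Reagents that add atoms: none
Why: Hydride reduction of the unsaturated acid gives the allylic alcohol with the E geometry intact.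

Step 13
Reactants: 19 allylic alcohol
Product: 20 [(2R,3R)-2,3-dimethyloxiran-2-yl]methanol
Conditions: Ti(OiPr)4 (10 mol %), D-(−)-diethyl tartrate (12 mol %), t-BuOOH, 4 Å MS, CH2Cl2, −20 °C
Reagents that add atoms: tert-butyl hydroperoxide, CC(C)(C)OO
Why: Sharpless asymmetric epoxidation; with the D-tartrate, oxygen is delivered to the face of the E allylic alcohol that gives the (2R,3R) epoxide, which maps onto the two side-chain centres of the target.

Step 14
Reactants: 20 epoxy alcohol
Product: 21 (2S,3R)-2,3-dimethyloxirane-2-carboxylic acid
Conditions: RuCl3 (2 mol %), NaIO4, MeCN–CCl4–H2O, 25 °C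
Reagents that add atoms: water, O
Why: Catalytically generated RuO4 oxidises the primary alcohol through the aldehyde hydrate to the acid without touching the epoxide; only the CIP label of C2 changes.

Step 15
Reactants: 17 diol; 21 epoxy acid
Product: 23 8β-epoxy ester 9α-alcohol, via mixed anhydride 22 (not isolated)
Conditions: 21, 2,4,6-trichlorobenzoyl chloride, Et3N, toluene, 25 °C; then 17, DMAP, 0 to 25 °C
Reagents that add atoms: none
Why: Yamaguchi esterification: the mixed anhydride acylates the C8 hydroxyl, which is flanked by CH groups, faster than the C9 hydroxyl, which is neopentyl and 1,3-diaxial to C4. The trans-diaxial arrangement rules out acyl migration.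

Step 16
Reactants: 23 hydroxy ester
Product: 24 9α-acetate
Conditions: Ac2O, DMAP, Et3N, CH2Cl2, 25–40 °C
Reagents that add atoms: acetic anhydride, CC(=O)OC(C)=O
Why: DMAP-catalysed acetylation of the one remaining, hindered secondary alcohol.

Step 17
Reactants: 24 bis-silyl ether
Product: 25 6α,12-diol
Conditions: HF·pyridine, pyridine, THF, 0 to 25 °C
Reagents that add atoms: none
Why: Fluoride cleaves both silyl ethers; the pyridine-buffered reagent spares the acetate, the epoxy ester and the enone.

Step 18
Reactants: 25 diol
Product: 28 lactone enone, via hydroxy enal 26 (not isolated), via lactol 27 (not isolated)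
Conditions: TEMPO (20 mol %), PhI(OAc)2, CH2Cl2, 25 °C
Reagents that add atoms: none
Why: Oxoammonium oxidation of the primary allylic alcohol to the enal, lactol formation with the 6α hydroxyl and a second oxidation give the α-methylene lactone. The ring fusion is trans because O6 and C11 are trans-diequatorial.

Step 19
Reactants: 28 lactone enone
Product: 29 C3 allylic alcohol
Conditions: NaBH4, CeCl3·7H2O, MeOH, −78 °C
Reagents that add atoms: none
Why: Luche reduction at −78 °C reduces the ring A enone carbonyl 1,2 fast enough to leave the methylene lactone and the esters. Hydride should enter from the convex face of ring A, but the C3 configuration is erased in step 20.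

Step 20
Reactants: 29 allylic alcohol
Product: 30 cis-fused diene ester
Conditions: Martin sulfurane, CH2Cl2, 0 °C
Reagents that add atoms: none
Why: Dehydration with Martin sulfurane: the allylic alkoxysulfonium ionises and the only available proton, H4, is lost (C10 is quaternary), giving the C1=C2–C3=C4 homoannular diene.

Step 21
Reactants: 30 cis-fused diene ester
Product: 31 cyclodecatriene ester (cold solution, used directly)
Conditions: hν (254 nm, low-pressure Hg lamp, quartz), degassed Et2O–pentane, −78 °C, to about half conversion; then −40 °C, dark, 30 min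
Reagents that add atoms: none
Why: Excitation of the homoannular diene (absorbing near 265–270 nm) leads to conrotatory 6π electrocyclic cleavage of the C5–C10 bond, the reaction type known from provitamin D and from ring-fused eudesma-1,3-dienes that open to cyclodeca-1,3,5-trienes. The ten-membered ring is not closed end to end: it appears when the bond shared by rings A and B breaks, so the two six-membered rings merge and no new σ-bond or stereocentre is formed (C5 and C10 become trigonal). The geometry of the two new double bonds is decided by the sense of conrotation, which follows the ground-state twist of the diene: a pseudo-equatorial substituent on C5 or C10 swings outward, a pseudo-axial one inward. In 30 the trans lactone holds ring B in the chair with O6 and C11 equatorial; with ring A on the α face, C5–C4 is then axial and C10–C1 equatorial on ring B, so on ring A C6 and the ester are pseudo-equatorial and H5 and C9 pseudo-axial. C6 and the ester therefore turn outward and H5 and C9 inward, which gives E C4=C5 and ring-cis C10=C1, while C2=C3 stays Z because it lay inside ring A. The step needs this torquoselectivity and the excitation of 30 in the presence of the product dienoate, which absorbs in the same region; low temperature, partial conversion and recovery of 30 answer the second point. The quaternary C10 blocks aromatisation, and [1,5]-hydrogen shifts are slow at −78 °C. The ring is born with C4 anti to H6; holding the solution at −40 °C in the dark lets it turn to the unstrained rotamer (H5 anti to H6) that exposes the required face of C4=C5, below the temperature of thermal disrotatory reclosure.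

Step 22
Reactants: 31 triene ester
Product: 32 target
Conditions: dimethyldioxirane (1 equiv based on 31), acetone–CH2Cl2, −40 °C
Reagents that add atoms: dimethyldioxirane, CC1(C)OO1
Why: The dioxirane transfers oxygen in a concerted step (E alkene to trans epoxide) and picks the twisted, trisubstituted C4=C5 bond over the ester-conjugated C10=C1 and C2=C3 bonds and the methylene lactone. Attack on the outer face of the relaxed ring (H5 anti to H6, as in 6,12-trans germacranolides) should give the (4R,5R) epoxide; unchanged 30 reacts more slowly and is recovered.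

## Compound list

1 | methyl 2,5-dihydroxybenzoate | COC(=O)c1cc(O)ccc1O | starting material
2 | methyl 3,6-dioxocyclohexa-1,4-diene-1-carboxylate | COC(=O)C1=CC(=O)C=CC1=O | intermediate
3 | pent-1-en-3-one (ethyl vinyl ketone) | CCC(=O)C=C | starting material
4 | (Z)-3-(tert-butyldimethylsilyloxy)penta-1,3-diene | C/C=C(\O[Si](C)(C)C(C)(C)C)C=C | intermediate
5 | cis-fused adduct: ring A C10–C1H2–C2H=C3(OTBS)–C4H(CH3)–C5H, ring B C5–C6(=O)–C7H=C8H–C9(=O)–C10(CO2Me); H5 and CO2Me β, C15 cis to C6 on ring A | O=C1C=CC(=O)[C@@]2(C(=O)OC)CC=C(O[Si](C)(C)C(C)(C)C)[C@@H](C)[C@@H]12 | intermediate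
6 | 6α-alcohol of 5 (C9 enone kept) | O[C@H]1C=CC(=O)[C@@]2(C(=O)OC)CC=C(O[Si](C)(C)C(C)(C)C)[C@@H](C)[C@@H]12 | intermediate
7 | 6α-tert-butyldimethylsilyl ether of 6 | CC(C)(C)[Si](C)(C)O[C@H]1C=CC(=O)[C@@]2(C(=O)OC)CC=C(O[Si](C)(C)C(C)(C)C)[C@@H](C)[C@@H]12 | intermediate
8 | 2-bromoprop-2-en-1-ol | OCC(Br)=C | starting material
9 | (2-bromoprop-2-enyloxy)(tert-butyl)dimethylsilane | C=C(Br)CO[Si](C)(C)C(C)(C)C | intermediate
10 | [3-(tert-butyldimethylsilyloxy)prop-1-en-2-yl]lithium | [Li]C(=C)CO[Si](C)(C)C(C)(C)C | intermediate
11 | lithium bis[3-(tert-butyldimethylsilyloxy)prop-1-en-2-yl]cuprate | [Li+].C=C(CO[Si](C)(C)C(C)(C)C)[Cu-]C(=C)CO[Si](C)(C)C(C)(C)C | intermediate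
12 | lithium C8=C9 enolate with the 7β alkenyl side chain | CC(C)(C)[Si](C)(C)O[C@H]1[C@H](C(=C)CO[Si](C)(C)C(C)(C)C)C=C(O[Li])[C@@]2(C(=O)OC)CC=C(O[Si](C)(C)C(C)(C)C)[C@@H](C)[C@@H]12 | intermediate
13 | 7β-[3-(silyloxy)prop-1-en-2-yl]-8α-hydroxy-9-ketone (6α-OTBS, ring A silyl enol ether) | CC(C)(C)[Si](C)(C)O[C@H]1[C@H](C(=C)CO[Si](C)(C)C(C)(C)C)[C@@H](O)C(=O)[C@@]2(C(=O)OC)CC=C(O[Si](C)(C)C(C)(C)C)[C@@H](C)[C@@H]12 | intermediate
14 | 8α,9α-diol | CC(C)(C)[Si](C)(C)O[C@H]1[C@H](C(=C)CO[Si](C)(C)C(C)(C)C)[C@@H](O)[C@@H](O)[C@@]2(C(=O)OC)CC=C(O[Si](C)(C)C(C)(C)C)[C@@H](C)[C@@H]12 | intermediate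
15 | 9α-hydroxy-8-ketone (ring A silyl enol ether) | CC(C)(C)[Si](C)(C)O[C@H]1[C@H](C(=C)CO[Si](C)(C)C(C)(C)C)C(=O)[C@@H](O)[C@@]2(C(=O)OC)CC=C(O[Si](C)(C)C(C)(C)C)[C@@H](C)[C@@H]12 | intermediate
16 | 9α-hydroxy-8-ketone with ring A 1-en-3-one | CC(C)(C)[Si](C)(C)O[C@H]1[C@H](C(=C)CO[Si](C)(C)C(C)(C)C)C(=O)[C@@H](O)[C@@]2(C(=O)OC)C=CC(=O)[C@@H](C)[C@@H]12 | intermediate
17 | 8β,9α-diol with ring A 1-en-3-one | CC(C)(C)[Si](C)(C)O[C@H]1[C@H](C(=C)CO[Si](C)(C)C(C)(C)C)[C@H](O)[C@@H](O)[C@@]2(C(=O)OC)C=CC(=O)[C@@H](C)[C@@H]12 | intermediate
18 | tiglic acid | C/C=C(\C)C(=O)O | starting material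
19 | (E)-2-methylbut-2-en-1-ol | C/C=C(\C)CO | intermediate
20 | [(2R,3R)-2,3-dimethyloxiran-2-yl]methanol | OC[C@@]1(C)O[C@@H]1C | intermediate
21 | (2S,3R)-2,3-dimethyloxirane-2-carboxylic acid | OC(=O)[C@@]1(C)O[C@@H]1C | intermediate
22 | mixed anhydride of 21 with 2,4,6-trichlorobenzoic acid | O=C(OC(=O)c1c(Cl)cc(Cl)cc1Cl)[C@@]1(C)O[C@@H]1C | intermediate
23 | 8β-[(2S,3R)-epoxy ester], 9α-alcohol | CC(C)(C)[Si](C)(C)O[C@H]1[C@H](C(=C)CO[Si](C)(C)C(C)(C)C)[C@H](OC(=O)[C@@]3(C)O[C@@H]3C)[C@@H](O)[C@@]2(C(=O)OC)C=CC(=O)[C@@H](C)[C@@H]12 | intermediate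
24 | 8β-epoxy ester, 9α-acetate, bis-silyl ether | CC(C)(C)[Si](C)(C)O[C@H]1[C@H](C(=C)CO[Si](C)(C)C(C)(C)C)[C@H](OC(=O)[C@@]3(C)O[C@@H]3C)[C@@H](OC(C)=O)[C@@]2(C(=O)OC)C=CC(=O)[C@@H](C)[C@@H]12 | intermediate
25 | 6α,12-diol | O[C@H]1[C@H](C(=C)CO)[C@H](OC(=O)[C@@]3(C)O[C@@H]3C)[C@@H](OC(C)=O)[C@@]2(C(=O)OC)C=CC(=O)[C@@H](C)[C@@H]12 | intermediate
26 | 6α-hydroxy 12-enal | O[C@H]1[C@H](C(=C)C=O)[C@H](OC(=O)[C@@]3(C)O[C@@H]3C)[C@@H](OC(C)=O)[C@@]2(C(=O)OC)C=CC(=O)[C@@H](C)[C@@H]12 | intermediate
27 | 6,12-lactol (both anomers) | C=C1C(O)O[C@H]2[C@H]1[C@H](OC(=O)[C@@]4(C)O[C@@H]4C)[C@@H](OC(C)=O)[C@@]3(C(=O)OC)C=CC(=O)[C@@H](C)[C@@H]23 | intermediate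
28 | trans-fused α-methylene lactone with ring A 1-en-3-one | C=C1C(=O)O[C@H]2[C@H]1[C@H](OC(=O)[C@@]4(C)O[C@@H]4C)[C@@H](OC(C)=O)[C@@]3(C(=O)OC)C=CC(=O)[C@@H](C)[C@@H]23 | intermediate
29 | C3 allylic alcohol of 28 (hydroxyl cis to C15) | C=C1C(=O)O[C@H]2[C@H]1[C@H](OC(=O)[C@@]4(C)O[C@@H]4C)[C@@H](OC(C)=O)[C@@]3(C(=O)OC)C=C[C@@H](O)[C@@H](C)[C@@H]23 | intermediate
30 | cis-fused 1,3-diene ester: H5 and CO2Me β (ring A on the α face), 6α,12-lactone, 8β-epoxy ester, 9α-acetate | C=C1C(=O)O[C@H]2[C@H]1[C@H](OC(=O)[C@@]4(C)O[C@@H]4C)[C@@H](OC(C)=O)[C@@]3(C(=O)OC)C=CC=C(C)[C@@H]23 | intermediate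
31 | 4,5-deoxy target: ring-cis C10=C1, Z C2=C3, E C4=C5 trienoate | C=C1C(=O)O[C@H]2[C@H]1[C@H](OC(=O)[C@@]3(C)O[C@@H]3C)[C@@H](OC(C)=O)/C(C(=O)OC)=C\C=C/C(C)=C/2 | intermediate
32 | methyl (4R,5R,6S,7R,8S,9S)-9-acetoxy-4,5-epoxy-8-[(2S,3R)-2,3-dimethyloxirane-2-carbonyloxy]germacra-1(10),2,11(13)-trien-12,6-olid-14-oate (C10=C1 ring-cis, C2=C3 Z) | C=C1C(=O)O[C@H]2[C@H]1[C@H](OC(=O)[C@@]1(C)O[C@@H]1C)[C@@H](OC(C)=O)/C(C(=O)OC)=C\C=C/[C@@]1(C)O[C@H]21 | target

## Step count and least certain steps

Total: 22 steps. Longest linear sequence: 17 steps (steps 1, 3–5, 7–11, 15–22) from methyl 2,5-dihydroxybenzoate.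

**Step 21 (key step).** The opening may run in the other conrotatory sense if ring B leaves the chair that sets the twist of the diene. The product dienoate also absorbs the same light, so it can be lost by secondary photoisomerisation, or it can reclose thermally before it is oxidised. Fallback, from 30 back to 31: closed-loop flow irradiation in which the cold photolysate passes continuously over silica gel loaded with AgNO3. The strained E alkene binds silver and is held as the silver nitrate complex of 31 F1, out of the light and unable to reclose, while unchanged 30 returns to the lamp. Washing the support with cold aqueous NaCl releases 31 for step 22.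

**Step 3.** Uncatalysed cycloaddition of the very reactive quinone may compete with the catalysed path and erode facial control, or the Lewis acid may desilylate the diene. Fallback, from 2 and 4 back to 6: cycloaddition without catalyst in CH2Cl2 at −40 °C gives racemic 5 F2, and step 4 then gives racemic 6 F3. A lipase with vinyl acetate, chosen so that the unwanted antipode is the one acylated, converts it into the acetate of ent-6 F4, and 6 is separated by chromatography.

**Step 4.** Hydride may attack C9, which is the more electrophilic carbonyl (part of a β-keto ester), or both carbonyls. Fallback, from 5 back to 7: both carbonyls are reduced from the convex face (NaBH4, CeCl3·7H2O, −40 °C) to the 6α,9α-diol F5. Only the unhindered C6 hydroxyl is silylated (TBSCl, imidazole) to the mono-silyl ether F6, and the remaining allylic C9 alcohol is re-oxidised with MnO2 to 7.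

**Step 15.** Acylation may occur at C9 or on both hydroxyls, or the axial C8 hydroxyl may close onto the syn-axial C14 ester under the basic conditions. Fallback, from 15 back to 24: the only hydroxyl of 15 is acetylated (Ac2O, DMAP) to the 9α-acetoxy-8-ketone F7. The ketone is reduced along the equatorial trajectory with LiBH(s-Bu)3 to the 8β-alcohol F8, which is esterified with 22 to the silyl enol ether diester F9. Saegusa oxidation with Pd(OAc)2 then gives 24.

**Step 20.** The allyl cation may be captured by the fluoroalkoxide, or a neighbouring group on C10 may shift, instead of proton loss. Fallback, from 29 back to 30: the alcohol is converted into the allylic methyl carbonate F10 (ClCO2Me, pyridine) and treated with Pd(PPh3)4 in THF at 60 °C. The π-allyl complex of divalent palladium loses H4 by β-hydride elimination; H4 is the only β-hydrogen.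

## Further compounds

F1 | step 21 | silver nitrate complex of 31 | C=C1C(=O)O[C@H]2[C@H]1[C@H](OC(=O)[C@@]3(C)O[C@@H]3C)[C@@H](OC(C)=O)/C(C(=O)OC)=C\C=C/C(C)=C/2.[Ag+].[O-][N+](=O)[O-]
F2 | step 3 | racemic 5 (relative configuration shown) | O=C1C=CC(=O)[C@@]2(C(=O)OC)CC=C(O[Si](C)(C)C(C)(C)C)[C@@H](C)[C@@H]12
F3 | step 3 | racemic 6 (relative configuration shown) | O[C@H]1C=CC(=O)[C@@]2(C(=O)OC)CC=C(O[Si](C)(C)C(C)(C)C)[C@@H](C)[C@@H]12
F4 | step 3 | acetate of ent-6 | CC(=O)O[C@@H]1C=CC(=O)[C@]2(C(=O)OC)CC=C(O[Si](C)(C)C(C)(C)C)[C@H](C)[C@H]12
F5 | step 4 | 6α,9α-diol from double reduction of 5 | O[C@H]1C=C[C@@H](O)[C@@]2(C(=O)OC)CC=C(O[Si](C)(C)C(C)(C)C)[C@@H](C)[C@@H]12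
F6 | step 4 | 6α-silyl ether 9α-alcohol | CC(C)(C)[Si](C)(C)O[C@H]1C=C[C@@H](O)[C@@]2(C(=O)OC)CC=C(O[Si](C)(C)C(C)(C)C)[C@@H](C)[C@@H]12
F7 | step 15 | 9α-acetoxy-8-ketone (ring A silyl enol ether) | CC(C)(C)[Si](C)(C)O[C@H]1[C@H](C(=C)CO[Si](C)(C)C(C)(C)C)C(=O)[C@@H](OC(C)=O)[C@@]2(C(=O)OC)CC=C(O[Si](C)(C)C(C)(C)C)[C@@H](C)[C@@H]12
F8 | step 15 | 8β-alcohol 9α-acetate (ring A silyl enol ether) | CC(C)(C)[Si](C)(C)O[C@H]1[C@H](C(=C)CO[Si](C)(C)C(C)(C)C)[C@H](O)[C@@H](OC(C)=O)[C@@]2(C(=O)OC)CC=C(O[Si](C)(C)C(C)(C)C)[C@@H](C)[C@@H]12
F9 | step 15 | 8β-epoxy ester 9α-acetate (ring A silyl enol ether) | CC(C)(C)[Si](C)(C)O[C@H]1[C@H](C(=C)CO[Si](C)(C)C(C)(C)C)[C@H](OC(=O)[C@@]3(C)O[C@@H]3C)[C@@H](OC(C)=O)[C@@]2(C(=O)OC)CC=C(O[Si](C)(C)C(C)(C)C)[C@@H](C)[C@@H]12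
F10 | step 20 | C3 allylic methyl carbonate of 29 | C=C1C(=O)O[C@H]2[C@H]1[C@H](OC(=O)[C@@]4(C)O[C@@H]4C)[C@@H](OC(C)=O)[C@@]3(C(=O)OC)C=C[C@@H](OC(=O)OC)[C@@H](C)[C@@H]23
A1 | alternative 1 | cis,anti,cis tricyclic photoadduct (bicyclo[2.2.0]hexane on ring B) | C=C1C(=O)O[C@H]2[C@H]1[C@H](O[Si](C)(C)C(C)(C)C)C(=O)[C@]3(C)[C@H]4CC[C@@]4(C)[C@H]23
A2 | alternative 1 | 8β-silyloxy-9-oxo enone lactone with C14 methyl | C=C1C(=O)O[C@H]2[C@H]1[C@H](O[Si](C)(C)C(C)(C)C)C(=O)C(C)=C2
A3 | alternative 1 | 1-methylcyclobutene | CC1=CCC1
A4 | alternative 2 | ten-membered 1-en-10-one with E C4=C5 | C=C(CO[Si](C)(C)C(C)(C)C)[C@@H]1[C@H](OCc2ccc(OC)cc2)[C@@H](OCOC)C(=O)/C=C\C/C(C)=C/[C@H]1O[Si](C)(C)C(C)(C)C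
A5 | alternative 2 | 10-ethynyl-5-isopropenyl cyclohexanol (ethynyl and isopropenyl trans) | CC(C)(C)[Si](C)(C)O[C@H]1[C@H](C(=C)CO[Si](C)(C)C(C)(C)C)[C@H](OCc2ccc(OC)cc2)[C@@H](OCOC)[C@@](O)(C#C)[C@@H]1C(C)=C
A6 | alternative 3 | ten-membered 9-hydroxy triene lactone | C=C1C(=O)O[C@H]2[C@H]1[C@H](OCc3ccc(OC)cc3)[C@@H](O)/C(CO[Si](C)(C)C(C)(C)C)=C\C=C/C(C)=C/2
A7 | alternative 3 | seco C9 aldehyde with C10 vinyl iodide | C=C1C(=O)O[C@H](/C=C(C)/C=C\C=C(/I)CO[Si](C)(C)C(C)(C)C)[C@H]1[C@H](OCc2ccc(OC)cc2)C=O
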